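The data were computed from invented constants; the scatter is artificial.

I begin by comparing two rates at one moment, because I take target and isomer of the product to be made side by side from substrate and reagent. The asked flask has been followed as the midnight run; the noon run has more reagent.

common to all: substrate 0.091 M
- midnight: reagent 0.109 M; the very flask that is asked about, followed so far
- noon: reagent 0.16 M; run made earlier
- flask: reagent 0.109 M; time 2.5 min

| run | time / s | target / % | isomer of the product / % |
|---|---|---|---|
| midnight | 15.0 | 42.3 | 23.5 |
| midnight | 30.0 | 51.1 | 22.4 |
| midnight | 50.0 | 59.2 | 19.7 |
| midnight | 60.0 | 61.5 | 17.0 |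
| midnight | 80.0 | 65.0 | 12.9 |
| noon | 10.0 | 46.0 | 24.4 |
| noon | 15.0 | 50.3 | 25.6 |
| noon | 30.0 | 61.7 | 24.1 |
| noon | 60.0 | 68.8 | 18.3 |
| noon | 120 | 73.3 | 8.2 |

(each reading ± 1 percentage point)

- a reading or a percentage of target counts all its forms, free or not

1. ratio of target to isomer of the product at 0.40 s
2. ratio of target to isomer of the product at 8.0 s
3. ratio of target to isomer of the product at 2.5 min
4. which of target and isomer of the product there is more of at 2.5 min

In the midnight run the isomer falls late on, from 19.7% to 12.9% between 50.0 s and 80.0 s, which reads as a net loss of 0.0141 s⁻¹. Adding that loss back to the earliest noon reading, at 10.0 s, gives my estimate of the split, the rate into target over the rate into isomer at one moment (the selectivity factor): 1.64. It is a rough estimate, and the scatter of the readings is in it. At 15.0 s the raw ratios are 1.80 at midnight and 1.96 at noon, which is no clear difference with 1 percentage point on each reading, so I take the split to be independent of reagent.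

Now the flask in slow motion. At that rate the loss of isomer by 0.40 s comes to about 0.564% of itself, so I expect the ratio to stand at the split. At 8.0 s I expect it between the split and the raw midnight ratio at 15.0 s. In the middle the isomer turns over and falls while target climbs. At 80.0 s target leads, 65.0% to 12.9%, and it is still rising. Carrying the same net loss over the remaining time takes the isomer to 4.80%, which is a rough estimate and not a bound.

The forecast gives 1.65, 1.72 and 14, with target ahead, and puts the isomer near 5%, “plus a little feed”.

The flask gives 1.63, 1.71 and 10.4, with target ahead, so the forecast's last ratio is high. The isomer ends at 6.53%, above my estimate.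

    substrate + reagent ⇌ target (K = 97.0 M⁻¹, k = 0.770 M⁻¹ s⁻¹)
    substrate + reagent ⇌ isomer of the product (K = 21.0 M⁻¹, k = 0.470 M⁻¹ s⁻¹)
    crystals ⇌ target, rate k3*(cs3 - [target]) while solid is left; crystals form when [target] > cs3 (solubility = 2.00 mM, k = 1.40 s⁻¹)
    target → over-reaction product (k = 0.0490 s⁻¹)

At 2.5 min in the flask the forward step to target runs at 1.6 times the forward step to isomer, with substrate at 7.02% and reagent at 22.4% of its own charge. By my split, 37.9% of the substrate reacting forward goes to isomer.

Take the same flask with 0.044 M of reagent. Both forward rates carry [substrate][reagent], so the split gives an early ratio of 1.64 there too. That flask computes to 1.63 at 0.40 s and 7.86 at 2.5 min.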